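**Retrosynthetic overview**

1. Target 25 ← sevenfold O-demethylation ← Heck coupling of a C4 bromide on ring A with 4-methoxystyrene ← acid epimerisation at C2 of a cis dihydrofuran on ring A.
2. Structural feature used: in the dihydrofuran fused to ring A (the resorcinol ring bearing the styryl group), C3 is a diarylmethine bonded to C3a of ring A and to C5' of the catechol-type ring B, and C2 is an O1-bonded benzylic carbon carrying the 4-hydroxyphenyl group. The C2–C3 bond is therefore cut so that C3 is a diaryl carbene and C2 is the OCH2 carbon of a 4-methoxybenzyl ether on O1.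
3. The carbene comes from the hydrazone of a diaryl ketone. The ketone is assembled by adding the 5-lithio derivative of the finished ring B dihydrobenzofuran to 2-bromo-4-methoxy-6-(4-methoxybenzyloxy)benzaldehyde, itself made from 1-bromo-3,5-dimethoxybenzene.
4. The ring B dihydrobenzofuran is made by the same insertion and C2 epimerisation, starting from 5-bromo-o-vanillin, 4-methoxybenzyl chloride and 1-bromo-3,5-dimethoxybenzene.
5. Ring order: dihydrofuran on ring B (step 5), then dihydrofuran on ring A (step 13). C4 of ring A carries bromine as a placeholder for the styryl group until both rings exist.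

Key step: step 13

Assumption: Rh2(R-PTAD)4 (PTAD = 1-adamantyl(phthalimido)acetate) is taken as the catalyst hand that gives (3R) in the ring B closure, and that hand is changed if a model 2-benzyloxybenzophenone hydrazone shows the reverse sense. For the ring A closure, the enantiomer of Rh2(PTAD)4 is chosen to deliver (3S), with the sense checked on a model hydrazone.

Abbreviation used in names: "ArB" = (2R,3R)-3-(3,5-dimethoxyphenyl)-7-methoxy-2-(4-methoxyphenyl)-2,3-dihydro-1-benzofuran-5-yl.

**Ring B dihydrobenzofuran (steps 1–6)**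

Step 1
Reactants: 1 5-bromo-2-hydroxy-3-methoxybenzaldehyde; 2 4-methoxybenzyl chloride
Product: 3 5-bromo-3-methoxy-2-[(4-methoxybenzyl)oxy]benzaldehyde
Conditions: K2CO3, DMF, 60 °C
Reagents that add atoms: none
Why: Williamson ether synthesis, in which the potassium phenoxide of 1 displaces the benzylic chloride of 2 by SN2 while the aldehyde and the aryl bromide are inert to carbonate.

Step 2
Reactants: 4 1-bromo-3,5-dimethoxybenzene; 3 aldehyde from step 1
Product: 6 {5-bromo-3-methoxy-2-[(4-methoxybenzyl)oxy]phenyl}(3,5-dimethoxyphenyl)methanol (racemic), via 3,5-dimethoxyphenylmagnesium bromide 5 (not isolated)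
Conditions: 4, Mg, I2 (cat.), THF, reflux; then 3, THF, 0 °C → rt; H2O
Reagents that add atoms: none
Why: Grignard addition to an aldehyde, which is far faster than any exchange of the arylmagnesium bromide with the aryl bromide of 3; the new carbinol centre is racemic and is removed in step 3.

Step 3
Reactants: 6 diaryl carbinol
Product: 7 {5-bromo-3-methoxy-2-[(4-methoxybenzyl)oxy]phenyl}(3,5-dimethoxyphenyl)methanone
Conditions: Dess–Martin periodinane, CH2Cl2, rt
Reagents that add atoms: none
Why: Dess–Martin oxidation of a secondary diaryl carbinol to the benzophenone under near-neutral conditions that spare the 4-methoxybenzyl ether.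

Step 4
Reactants: 7 benzophenone
Product: 8 hydrazone of 7 (E/Z mixture)
Conditions: N2H4·H2O (excess), AcOH (cat.), EtOH, reflux
Reagents that add atoms: hydrazine (used as hydrate), NN
Why: Hydrazone formation by acid-catalysed condensation, with excess hydrazine suppressing azine formation; the C=N geometry is irrelevant because it is lost in the diazo compound.

Step 5
Reactants: 8 hydrazone
Product: 10 (2S,3R)-5-bromo-3-(3,5-dimethoxyphenyl)-7-methoxy-2-(4-methoxyphenyl)-2,3-dihydro-1-benzofuran (2,3-cis), via diaryldiazomethane 9 (not isolated)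
Conditions: activated MnO2, CH2Cl2, 0 °C; then Rh2(R-PTAD)4 (1 mol%), 0 °C → rt
Reagents that add atoms: none
Why: MnO2 dehydrogenation of the hydrazone followed by dirhodium-catalysed enantioselective intramolecular 1,5 C–H insertion of the donor/donor carbene into the ArO–CH2–Ar bond, the established route to cis-2,3-diaryl-2,3-dihydrobenzofurans; the catalyst sets C3 (R) by carbene face selection and the cis C2 (S) follows from the insertion transition state.

Step 6
Reactants: 10 cis dihydrobenzofuran
Product: 11 (2R,3R)-5-bromo-3-(3,5-dimethoxyphenyl)-7-methoxy-2-(4-methoxyphenyl)-2,3-dihydro-1-benzofuran (2,3-trans)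
Conditions: TFA, CH2Cl2, 0 °C → rt
Reagents that add atoms: none
Why: Acid-promoted epimerisation, in which reversible heterolysis of the O1–C2 bond gives a 4-methoxybenzylic cation that recloses to the thermodynamically preferred trans ring, inverting C2 to R while C3, which cannot ionise, keeps its configuration.

**Ring A aldehyde (steps 7–9)**

Step 7
Reactants: 4 1-bromo-3,5-dimethoxybenzene
Product: 13 2-bromo-4,6-dimethoxybenzaldehyde, via aryliminium chloride 12 (not isolated)
Conditions: POCl3, DMF, 0 → 90 °C; then H2O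
Reagents that add atoms: N,N-dimethylformamide, CN(C)C=O; water, O
Why: Vilsmeier–Haack formylation, in which the chloroiminium electrophile attacks the position ortho to bromine (para to one methoxy group, ortho to the other) in preference to the more crowded position between the two methoxy groups, and the iminium salt is hydrolysed on work-up.

Step 8
Reactants: 13 2-bromo-4,6-dimethoxybenzaldehyde
Product: 14 2-bromo-6-hydroxy-4-methoxybenzaldehyde
Conditions: BCl3 (1.2 equiv), CH2Cl2, −78 → 0 °C; then H2O
Reagents that add atoms: none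
Why: Chelation-directed Lewis-acid ether cleavage, in which BCl3 bound to the formyl oxygen removes only the methyl group of the ortho methoxy group through a six-membered boron chelate and leaves the para methoxy group.

Step 9
Reactants: 14 2-bromo-6-hydroxy-4-methoxybenzaldehyde; 2 4-methoxybenzyl chloride
Product: 15 2-bromo-4-methoxy-6-[(4-methoxybenzyl)oxy]benzaldehyde
Conditions: K2CO3, DMF, 60 °C
Reagents that add atoms: none
Why: Williamson ether synthesis of the ortho-formyl phenol with the benzylic chloride; the group installed here is not a protecting group but the future C2 and its aryl substituent.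

**Union, key step and endgame (steps 10–16)**

Step 10
Reactants: 11 trans bromo dihydrobenzofuran; 15 ring A aldehyde
Product: 17 {2-bromo-4-methoxy-6-[(4-methoxybenzyl)oxy]phenyl}(ArB)methanol (both carbinol epimers), via aryllithium 16 (not isolated)
Conditions: 11, n-BuLi, THF, −78 °C; then 15, −78 → 0 °C; H2O
Reagents that add atoms: none
Why: Bromine–lithium exchange followed by 1,2-addition to the aldehyde; exchange at −78 °C outruns deprotonation of the benzylic C3–H of 11, addition to the formyl group outruns exchange with the bromide of 15, and the two carbinol epimers converge in step 11.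

Step 11
Reactants: 17 diaryl carbinol
Product: 18 {2-bromo-4-methoxy-6-[(4-methoxybenzyl)oxy]phenyl}(ArB)methanone
Conditions: Dess–Martin periodinane, CH2Cl2, rt
Reagents that add atoms: none
Why: Dess–Martin oxidation of the hindered bis-benzylic alcohol to the diaryl ketone without touching the benzyl ether or the dihydrobenzofuran.

Step 12
Reactants: 18 diaryl ketone
Product: 19 hydrazone of 18 (E/Z mixture)
Conditions: N2H4·H2O (large excess), AcOH (cat.), n-BuOH, 110 °C
Reagents that add atoms: hydrazine (used as hydrate), NN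
Why: Hydrazone formation by condensation, run under forcing conditions because the carbonyl group is flanked by bromine and the benzyloxy group; the electron-rich bromoarene should resist substitution by hydrazine in the absence of copper.

Step 13
Reactants: 19 hydrazone
Product: 21 (2R,3S)-4-bromo-3-(ArB)-6-methoxy-2-(4-methoxyphenyl)-2,3-dihydro-1-benzofuran (ring A dihydrofuran cis), via diaryldiazomethane 20 (not isolated)
Conditions: activated MnO2, CH2Cl2, 0 °C; then Rh2(PTAD)4 (2 mol%; the enantiomer that gives (2R,3S)-21), 0 °C → rt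
Reagents that add atoms: none
Why: MnO2 dehydrogenates 19 to diaryldiazomethane 20, which loses N2 on the dirhodium tetracarboxylate to give a rhodium-bound diaryl (donor/donor) carbene at the future C3, and this carbon takes up one C–H bond of the ortho OCH2Ar group in a single asynchronous step in which hydrogen transfer runs ahead of C2–C3 bond formation. The closest known reaction is the dirhodium-catalysed enantioselective 1,5 C–H insertion of diazo compounds from 2-benzyloxybenzophenone hydrazones to cis-2,3-diaryl-2,3-dihydrobenzofurans, of which step 5 is a plain case. The five-membered O1–C2–C3–C3a–C7a ring closes by this intramolecular 1,5-insertion, the only ring size the ortho tether permits. C3 is set by the catalyst, whose chiral carboxylate pocket exposes one carbene face (to give 3S) and should override the remote ring B centres, while C2 arises as the cis (2R) isomer from the compact insertion transition state and is corrected in step 14. The step needs site selectivity and chemoselectivity: the only C–H bonds within reach are the two of the 4-methoxybenzyl ether, activated by oxygen and by the electron-rich aryl group; the weakly electrophilic carbene should leave the methoxyarenes alone; and bromine at C4 keeps any alkene away from the carbene while the two ortho substituents slow bimolecular azine formation.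

Step 14
Reactants: 21 cis bromide
Product: 22 (2S,3S)-4-bromo-3-(ArB)-6-methoxy-2-(4-methoxyphenyl)-2,3-dihydro-1-benzofuran (both dihydrofurans trans)
Conditions: TFA, CH2Cl2, 0 °C → rt
Reagents that add atoms: none
Why: Acid-promoted epimerisation through reversible O1–C2 heterolysis to the 4-methoxybenzylic cation and reclosure to the trans ring, turning C2 from R to S under thermodynamic control; C3 is untouched and the already-trans ring B can only return to itself.

Step 15
Reactants: 22 trans bromide; 23 4-methoxystyrene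
Product: 24 (2S,3S)-3-(ArB)-6-methoxy-2-(4-methoxyphenyl)-4-[(E)-2-(4-methoxyphenyl)ethenyl]-2,3-dihydro-1-benzofuran (heptamethyl ether of the target)
Conditions: Pd2(dba)3 (2.5 mol%), P(t-Bu)3 (10 mol%), Cs2CO3, dioxane, 100 °C
Reagents that add atoms: none
Why: Heck reaction, in which oxidative addition of the ortho-substituted aryl bromide to zerovalent palladium bearing the bulky electron-rich phosphine, β-selective insertion of the styrene and syn β-hydride elimination should give the E stilbene; carbonate is too weak a base to open or epimerise the dihydrobenzofurans.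

Step 16
Reactants: 24 heptamethyl ether
Product: 25 CNP0172909.1, (2S,3S)-3-[(2R,3R)-3-(3,5-dihydroxyphenyl)-7-hydroxy-2-(4-hydroxyphenyl)-2,3-dihydro-1-benzofuran-5-yl]-2-(4-hydroxyphenyl)-4-[(E)-2-(4-hydroxyphenyl)ethenyl]-2,3-dihydro-1-benzofuran-6-ol
Conditions: BBr3 (excess), CH2Cl2, −78 °C → rt; then ice-water
Reagents that add atoms: none
Why: Lewis-acid cleavage of aryl methyl ethers with BBr3 (bromide attacks the methyl group of each O–B adduct), applied to all seven methoxy groups; both dihydrofuran rings are already in their preferred trans form, so any reversible C2–O ionisation returns the same configuration.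

**Compound list**

1 | 5-bromo-2-hydroxy-3-methoxybenzaldehyde | COc1cc(Br)cc(C=O)c1O | starting material
2 | 4-methoxybenzyl chloride | COc1ccc(CCl)cc1 | starting material
3 | 5-bromo-3-methoxy-2-[(4-methoxybenzyl)oxy]benzaldehyde | COc1ccc(COc2c(C=O)cc(Br)cc2OC)cc1 | intermediate
4 | 1-bromo-3,5-dimethoxybenzene | COc1cc(Br)cc(OC)c1 | starting material
5 | 3,5-dimethoxyphenylmagnesium bromide | COc1cc([Mg]Br)cc(OC)c1 | intermediate
6 | {5-bromo-3-methoxy-2-[(4-methoxybenzyl)oxy]phenyl}(3,5-dimethoxyphenyl)methanol, racemic | COc1ccc(COc2c(C(O)c3cc(OC)cc(OC)c3)cc(Br)cc2OC)cc1 | intermediate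
7 | {5-bromo-3-methoxy-2-[(4-methoxybenzyl)oxy]phenyl}(3,5-dimethoxyphenyl)methanone | COc1ccc(COc2c(C(=O)c3cc(OC)cc(OC)c3)cc(Br)cc2OC)cc1 | intermediate
8 | hydrazone of 7 | COc1ccc(COc2c(C(=NN)c3cc(OC)cc(OC)c3)cc(Br)cc2OC)cc1 | intermediate
9 | 5-bromo-1-[diazo(3,5-dimethoxyphenyl)methyl]-3-methoxy-2-[(4-methoxybenzyl)oxy]benzene | COc1ccc(COc2c(C(=[N+]=[N-])c3cc(OC)cc(OC)c3)cc(Br)cc2OC)cc1 | intermediate
10 | (2S,3R)-5-bromo-3-(3,5-dimethoxyphenyl)-7-methoxy-2-(4-methoxyphenyl)-2,3-dihydro-1-benzofuran (cis) | Brc1cc(OC)c2c(c1)[C@@H](c1cc(OC)cc(OC)c1)[C@@H](c1ccc(OC)cc1)O2 | intermediate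
11 | (2R,3R)-5-bromo-3-(3,5-dimethoxyphenyl)-7-methoxy-2-(4-methoxyphenyl)-2,3-dihydro-1-benzofuran (trans) | Brc1cc(OC)c2c(c1)[C@@H](c1cc(OC)cc(OC)c1)[C@H](c1ccc(OC)cc1)O2 | intermediate
12 | [(2-bromo-4,6-dimethoxyphenyl)methylidene]dimethyliminium chloride | COc1cc(OC)c(C=[N+](C)C)c(Br)c1.[Cl-] | intermediate
13 | 2-bromo-4,6-dimethoxybenzaldehyde | COc1cc(OC)c(C=O)c(Br)c1 | intermediate
14 | 2-bromo-6-hydroxy-4-methoxybenzaldehyde | COc1cc(O)c(C=O)c(Br)c1 | intermediate
15 | 2-bromo-4-methoxy-6-[(4-methoxybenzyl)oxy]benzaldehyde | COc1ccc(COc2cc(OC)cc(Br)c2C=O)cc1 | intermediate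
16 | [(2R,3R)-3-(3,5-dimethoxyphenyl)-7-methoxy-2-(4-methoxyphenyl)-2,3-dihydro-1-benzofuran-5-yl]lithium | [Li]c1cc(OC)c2c(c1)[C@@H](c1cc(OC)cc(OC)c1)[C@H](c1ccc(OC)cc1)O2 | intermediate
17 | {2-bromo-4-methoxy-6-[(4-methoxybenzyl)oxy]phenyl}[(2R,3R)-3-(3,5-dimethoxyphenyl)-7-methoxy-2-(4-methoxyphenyl)-2,3-dihydro-1-benzofuran-5-yl]methanol, both carbinol epimers | COc1ccc(COc2cc(OC)cc(Br)c2C(O)c2cc(OC)c3c(c2)[C@@H](c2cc(OC)cc(OC)c2)[C@H](c2ccc(OC)cc2)O3)cc1 | intermediate
18 | {2-bromo-4-methoxy-6-[(4-methoxybenzyl)oxy]phenyl}[(2R,3R)-3-(3,5-dimethoxyphenyl)-7-methoxy-2-(4-methoxyphenyl)-2,3-dihydro-1-benzofuran-5-yl]methanone | COc1ccc(COc2cc(OC)cc(Br)c2C(=O)c2cc(OC)c3c(c2)[C@@H](c2cc(OC)cc(OC)c2)[C@H](c2ccc(OC)cc2)O3)cc1 | intermediate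
19 | hydrazone of 18 | COc1ccc(COc2cc(OC)cc(Br)c2C(=NN)c2cc(OC)c3c(c2)[C@@H](c2cc(OC)cc(OC)c2)[C@H](c2ccc(OC)cc2)O3)cc1 | intermediate
20 | (2R,3R)-5-(diazo{2-bromo-4-methoxy-6-[(4-methoxybenzyl)oxy]phenyl}methyl)-3-(3,5-dimethoxyphenyl)-7-methoxy-2-(4-methoxyphenyl)-2,3-dihydro-1-benzofuran | COc1ccc(COc2cc(OC)cc(Br)c2C(=[N+]=[N-])c2cc(OC)c3c(c2)[C@@H](c2cc(OC)cc(OC)c2)[C@H](c2ccc(OC)cc2)O3)cc1 | intermediate
21 | (2R,3S)-4-bromo-3-[(2R,3R)-3-(3,5-dimethoxyphenyl)-7-methoxy-2-(4-methoxyphenyl)-2,3-dihydro-1-benzofuran-5-yl]-6-methoxy-2-(4-methoxyphenyl)-2,3-dihydro-1-benzofuran (ring A dihydrofuran cis) | Brc1cc(OC)cc2c1[C@H](c1cc(OC)c3c(c1)[C@@H](c1cc(OC)cc(OC)c1)[C@H](c1ccc(OC)cc1)O3)[C@H](c1ccc(OC)cc1)O2 | intermediate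
22 | (2S,3S)-4-bromo-3-[(2R,3R)-3-(3,5-dimethoxyphenyl)-7-methoxy-2-(4-methoxyphenyl)-2,3-dihydro-1-benzofuran-5-yl]-6-methoxy-2-(4-methoxyphenyl)-2,3-dihydro-1-benzofuran (both rings trans) | Brc1cc(OC)cc2c1[C@H](c1cc(OC)c3c(c1)[C@@H](c1cc(OC)cc(OC)c1)[C@H](c1ccc(OC)cc1)O3)[C@@H](c1ccc(OC)cc1)O2 | intermediate
23 | 4-methoxystyrene | C=Cc1ccc(OC)cc1 | starting material
24 | (2S,3S)-3-[(2R,3R)-3-(3,5-dimethoxyphenyl)-7-methoxy-2-(4-methoxyphenyl)-2,3-dihydro-1-benzofuran-5-yl]-6-methoxy-2-(4-methoxyphenyl)-4-[(E)-2-(4-methoxyphenyl)ethenyl]-2,3-dihydro-1-benzofuran | COc1ccc(/C=C/c2cc(OC)cc3c2[C@H](c2cc(OC)c4c(c2)[C@@H](c2cc(OC)cc(OC)c2)[C@H](c2ccc(OC)cc2)O4)[C@@H](c2ccc(OC)cc2)O3)cc1 | intermediate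
25 | CNP0172909.1, (2S,3S)-3-[(2R,3R)-3-(3,5-dihydroxyphenyl)-7-hydroxy-2-(4-hydroxyphenyl)-2,3-dihydro-1-benzofuran-5-yl]-2-(4-hydroxyphenyl)-4-[(E)-2-(4-hydroxyphenyl)ethenyl]-2,3-dihydro-1-benzofuran-6-ol | Oc1ccc(/C=C/c2cc(O)cc3c2[C@H](c2cc(O)c4c(c2)[C@@H](c2cc(O)cc(O)c2)[C@H](c2ccc(O)cc2)O4)[C@@H](c2ccc(O)cc2)O3)cc1 | target

**Step count**

Total: 16 steps. Longest linear sequence: 13 steps (steps 1–6, then 10–16); the ring A aldehyde arm (steps 7–9) joins at step 10.

**Steps most likely to fail**

1. Step 13 (key step). The diazo carbon sits between two ortho substituents, so carbene formation on rhodium may be slow and the diazo compound may drain into azine or ketone. The remote ring B centres could also erode the catalyst's control of the carbene face, giving the wrong C3 epimer.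
Fallback (polar [4+1] annulation in place of carbene insertion), setting out from 11 and 14 and returning at 22: aryllithium 16 (from 11, n-BuLi, THF, −78 °C) is added to 14 that has first been deprotonated with NaH, which should give the ortho-hydroxy diaryl carbinol F1. Treatment with sodium 4-methylbenzenesulfinate in formic acid should convert it to the aryl sulfone F2, a base-triggered quinone methide precursor. 4-Methoxybenzyl chloride 2 and tetrahydrothiophene should give 1-(4-methoxybenzyl)tetrahydrothiophenium chloride F3. With Cs2CO3 in CH2Cl2, F2 should lose sulfinate to the ortho-quinone methide F4, which is attacked at its exocyclic carbon by the ylide of F3; the phenoxide then displaces tetrahydrothiophene in a 5-exo closure to the trans dihydrobenzofuran. Because ring B is already enantiopure, the two trans products, 22 and its ring A (2R,3R) diastereomer F5, are diastereomers and would be separated by chromatography.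

2. Step 12. Condensation at the doubly ortho-substituted carbonyl may stall, and prolonged heating with hydrazine invites attack at the ortho bromide with closure to an indazole.
Fallback (hydrazone by transimination of a ketimine instead of condensation with the ketone), setting out from 15 and 11 and returning at 19: aldehyde 15 with I2 in aqueous NH3/THF should give 2-bromo-4-methoxy-6-[(4-methoxybenzyl)oxy]benzonitrile F6. Aryllithium 16 (from 11) adds to the sterically open nitrile and a methanol quench should give the N–H ketimine F7. Exchange with hydrazine (N2H4·H2O, AcOH, EtOH, 60 °C) expels ammonia and should give hydrazone 19 under far milder conditions; the oxidation of step 11 is bypassed.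

3. Step 16. During the sevenfold demethylation the strong Lewis acid can protonate the stilbene or open the benzylic C2–O bonds, leading to intramolecular Friedel–Crafts cyclisation onto ring B or oligomerisation instead of clean phenol release.
Fallback (demethylate before the alkene is present), setting out from 22 and returning at 25: BBr3 on bromide 22 should give the hexaphenol bromide F8, which carries no acid-sensitive stilbene. Peracetylation (Ac2O, pyridine) should give the hexaacetate F9. Heck coupling with 4-acetoxystyrene (Pd(OAc)2, P(o-tol)3, Et3N, DMF, 100 °C) should give the heptaacetate F10, and mild methanolysis (K2CO3, MeOH, rt) should release 25.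

**Further compounds**

F1 | step 13 | 3-bromo-2-{hydroxy[(2R,3R)-3-(3,5-dimethoxyphenyl)-7-methoxy-2-(4-methoxyphenyl)-2,3-dihydro-1-benzofuran-5-yl]methyl}-5-methoxyphenol (both carbinol epimers) | COc1cc(O)c(C(O)c2cc(OC)c3c(c2)[C@@H](c2cc(OC)cc(OC)c2)[C@H](c2ccc(OC)cc2)O3)c(Br)c1
F2 | step 13 | 3-bromo-2-{[(2R,3R)-3-(3,5-dimethoxyphenyl)-7-methoxy-2-(4-methoxyphenyl)-2,3-dihydro-1-benzofuran-5-yl](4-methylbenzenesulfonyl)methyl}-5-methoxyphenol | COc1cc(O)c(C(c2cc(OC)c3c(c2)[C@@H](c2cc(OC)cc(OC)c2)[C@H](c2ccc(OC)cc2)O3)S(=O)(=O)c2ccc(C)cc2)c(Br)c1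
F3 | step 13 | 1-(4-methoxybenzyl)tetrahydrothiophenium chloride | COc1ccc(C[S+]2CCCC2)cc1.[Cl-]
F4 | step 13 | ortho-quinone methide, 3-bromo-5-methoxy-2-{[(2R,3R)-3-(3,5-dimethoxyphenyl)-7-methoxy-2-(4-methoxyphenyl)-2,3-dihydro-1-benzofuran-5-yl]methylidene}cyclohexa-3,5-dien-1-one (formed in the flask) | O=C1C=C(OC)C=C(Br)C1=Cc1cc(OC)c2c(c1)[C@@H](c1cc(OC)cc(OC)c1)[C@H](c1ccc(OC)cc1)O2
F5 | step 13 | (2R,3R)-4-bromo-3-[(2R,3R)-3-(3,5-dimethoxyphenyl)-7-methoxy-2-(4-methoxyphenyl)-2,3-dihydro-1-benzofuran-5-yl]-6-methoxy-2-(4-methoxyphenyl)-2,3-dihydro-1-benzofuran (unwanted trans diastereomer) | Brc1cc(OC)cc2c1[C@@H](c1cc(OC)c3c(c1)[C@@H](c1cc(OC)cc(OC)c1)[C@H](c1ccc(OC)cc1)O3)[C@H](c1ccc(OC)cc1)O2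
F6 | step 12 | 2-bromo-4-methoxy-6-[(4-methoxybenzyl)oxy]benzonitrile | COc1ccc(COc2cc(OC)cc(Br)c2C#N)cc1
F7 | step 12 | {2-bromo-4-methoxy-6-[(4-methoxybenzyl)oxy]phenyl}[(2R,3R)-3-(3,5-dimethoxyphenyl)-7-methoxy-2-(4-methoxyphenyl)-2,3-dihydro-1-benzofuran-5-yl]methanimine | COc1ccc(COc2cc(OC)cc(Br)c2C(=N)c2cc(OC)c3c(c2)[C@@H](c2cc(OC)cc(OC)c2)[C@H](c2ccc(OC)cc2)O3)cc1
F8 | step 16 | (2S,3S)-4-bromo-3-[(2R,3R)-3-(3,5-dihydroxyphenyl)-7-hydroxy-2-(4-hydroxyphenyl)-2,3-dihydro-1-benzofuran-5-yl]-2-(4-hydroxyphenyl)-2,3-dihydro-1-benzofuran-6-ol | Brc1cc(O)cc2c1[C@H](c1cc(O)c3c(c1)[C@@H](c1cc(O)cc(O)c1)[C@H](c1ccc(O)cc1)O3)[C@@H](c1ccc(O)cc1)O2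
F9 | step 16 | hexaacetate of F8 | Brc1cc(OC(C)=O)cc2c1[C@H](c1cc(OC(C)=O)c3c(c1)[C@@H](c1cc(OC(C)=O)cc(OC(C)=O)c1)[C@H](c1ccc(OC(C)=O)cc1)O3)[C@@H](c1ccc(OC(C)=O)cc1)O2
F10 | step 16 | heptaacetate of 25 | CC(=O)Oc1ccc(/C=C/c2cc(OC(C)=O)cc3c2[C@H](c2cc(OC(C)=O)c4c(c2)[C@@H](c2cc(OC(C)=O)cc(OC(C)=O)c2)[C@H](c2ccc(OC(C)=O)cc2)O4)[C@@H](c2ccc(OC(C)=O)cc2)O3)cc1
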